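Given 5.0 h, I ask how this flask's charge ends up shared, and I reckon in fractions of the charged starting material, working with the fraction left and not the fraction made.

starting material 1.0 mM; protic impurity 0.300 mM; time 5.0 h

    starting material + protic impurity → quenched substrate (k1 = 67 /M/s)
    isomer of the product A ⇌ isomer of the product B (K2 = 0.61, k2 = 0.0011 /s)
    target ⇌ isomer of the product A (K3 = 1.3, k3 = 0.0011 /s)
    starting material ⇌ target (K4 = 1.7, k4 = 0.012 /s)

* why nothing more happens at 5.0 h, or that something still does (forward and back rates have come level / it is still moving / all of the starting material has reacted)
* share of the starting material used up at 5.0 h
* target at 5.0 h, in percent of the starting material charged
* amount of target if the flask were left three thousand times as long, in percent of the starting material charged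

1. The protic impurity takes starting material one for one, with no way back. It is the limiting reagent of that step, so if its charge reacts to the end, the fraction left is 70.0 %. I call this fraction the pool: starting material, target and the two isomers together.

2. Within the pool, each equilibrium constant is a ratio of neighbours once forward and back rates are level. One part of starting material stands with 1.7 parts of target, 2.21 of isomer of the product A and 1.35 of isomer of the product B, which is 6.26 parts in total. Target therefore holds 27.2 % of the pool; I carry this equilibrium share of the pool forward.

3. The flask has time to get there. The forward half-lives are 0.96 min for starting material going to target, 0.18 h for target going to isomer of the product A, and 0.18 h for that isomer going on, and each is far shorter than 5.0 h. With starting material down at its equilibrium fraction of 11.2 %, the impurity's pseudo-first-order half-life is 1.54 min, also shorter than 5.0 h.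

4. So I expect level rates in this flask, with 88.8 % of the starting material used up and target at the share times the pool, 19.0 %, unchanged on long standing.

The forecast says forward and back rates have come level, with conversion 88.8 % (87.5 % to 90 %) and target 19 % (18 % to 20 %), and 19 % on long standing. Its grounds are that the impurity is “used up within a few minutes and permanently removes 30% of the charge”. My reckoning gives the same picture.

The simulated flask gives forward and back rates have come level, with 88.8 % used up, target at 19.0 %, and 19.0 % on long standing. Over the second half of the time, the largest change of any share in this flask is 0 percentage points. Target over everything not quenched in this flask reads 27.2 %, the carried share. In the neighbour flask with 0.75 mM of protic impurity, the pool is 25.0 %, so the share predicts 6.80 %, and that flask holds 6.79 % of target.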